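**Retrosynthetic overview**

1. The target comes from its 6,7-methylenedioxy-protected lactone by opening the dioxole acetal with BCl3 as the last step.
2. The lactone ring (O1–C2–C3–C3a–C7a) is disconnected at C7a–O1, leading back to a Z alpha-aryl acrylic acid. Feature: in the benzofuranone, C4 (OMe), C5 (acyl), C6 and C7 (oxygens) and C3a (acrylic unit) fill the benzene ring, so C7a holds its only hydrogen; C7a is ortho to C3a, and the carboxyl on C3 (future C2 and O1) can reach it through a six-membered palladacycle.
3. The acid comes from an aryl iodide and an alpha-stannyl cinnamate (C3a–C3 bond, Stille coupling); syn hydrostannation of methyl 3-phenylpropiolate fixes the Z geometry.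
4. The aryl iodide comes from sesamol by O-methylation, lithiation between the two oxygens with addition to 3-phenylpropanal, oxidation, and iodination.
5. Ring order: the benzene and dioxole rings are bought with sesamol, the lactone ring is the only ring closed (step 8), and the dioxole ring is opened last.

Key step: step 8

Remark on the chemistry: benzofuranone locants (O1, C2, C3, C3a, C4 to C7, C7a) are used for the lactones and the target, benzodioxole locants for the earlier compounds; the Z descriptor means phenyl cis to the carboxyl or lactone carbonyl, as the target SMILES shows.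

**Route**

Step 1
Reactants: 1 sesamol (1,3-benzodioxol-5-ol)
Product: 2 5-methoxy-1,3-benzodioxole
Conditions: MeI, K2CO3, acetone, reflux
Reagents that add atoms: iodomethane, CI
Why: Williamson ether synthesis, in which the phenoxide of sesamol is alkylated on oxygen by iodomethane while the dioxole acetal is inert to carbonate base.

Step 2
Reactants: 2 5-methoxy-1,3-benzodioxole; 3 3-phenylpropanal
Product: 5 rac-1-(5-methoxy-1,3-benzodioxol-4-yl)-3-phenylpropan-1-ol, via aryllithium 4 (not isolated)
Conditions: n-BuLi, THF, –78 → 0 °C; then 3, –78 °C; then H2O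
Reagents that add atoms: none
Why: Directed ortho-metalation followed by 1,2-addition to an aldehyde, where C4–H lies between the methoxy oxygen and a dioxole oxygen and is the most acidic and best-coordinated site, the aryllithium should add to the aldehyde at –78 °C faster than it enolises it, and the new carbinol centre forms as a racemate that step 3 removes.

Step 3
Reactants: 5 rac-1-(5-methoxy-1,3-benzodioxol-4-yl)-3-phenylpropan-1-ol
Product: 6 1-(5-methoxy-1,3-benzodioxol-4-yl)-3-phenylpropan-1-one
Conditions: Dess–Martin periodinane, CH2Cl2, rt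
Reagents that add atoms: none
Why: Dess–Martin oxidation of a secondary benzylic alcohol to the aryl ketone under neutral conditions that leave the electron-rich ring and the acetal untouched.

Step 4
Reactants: 6 1-(5-methoxy-1,3-benzodioxol-4-yl)-3-phenylpropan-1-one
Product: 7 1-(6-iodo-5-methoxy-1,3-benzodioxol-4-yl)-3-phenylpropan-1-one
Conditions: NIS, TFA (cat.), MeCN, rt
Reagents that add atoms: N-iodosuccinimide, O=C1CCC(=O)N1I
Why: Electrophilic aromatic iodination, in which C6 is ortho to the methoxy group, para to a dioxole oxygen and meta to the ketone so that all three groups direct iodine there, whereas C7 is para to the ketone and the side-chain phenyl ring is not activated.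

Step 5
Reactants: 8 methyl 3-phenylpropiolate
Product: 9 methyl (E)-3-phenyl-2-(tributylstannyl)prop-2-enoate (phenyl and ester cis)
Conditions: Bu3SnH, Pd(PPh3)4 (2 mol %), THF, 0 °C → rt
Reagents that add atoms: tributyltin hydride, CCCC[SnH](CCCC)CCCC
Why: Palladium-catalysed hydrostannation of an alkynoate, in which H and SnBu3 add syn across the triple bond with tin going to the carbon alpha to the ester, so that phenyl and ester end up cis as the target requires.

Step 6
Reactants: 7 1-(6-iodo-5-methoxy-1,3-benzodioxol-4-yl)-3-phenylpropan-1-one; 9 methyl (E)-3-phenyl-2-(tributylstannyl)prop-2-enoate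
Product: 10 methyl (Z)-2-[6-methoxy-7-(3-phenylpropanoyl)-1,3-benzodioxol-5-yl]-3-phenylprop-2-enoate
Conditions: Pd(PPh3)4 (10 mol %), CuI (20 mol %), CsF (2 equiv), DMF, 45 °C
Reagents that add atoms: none
Why: Stille cross-coupling with copper and fluoride assistance, which speeds transmetalation of the hindered alpha-stannyl acrylate and suppresses cine substitution, and which proceeds with retention at the vinyl carbon so that the aryl group takes the place of tin trans to phenyl and the Z ester results.

Step 7
Reactants: 10 methyl (Z)-2-[6-methoxy-7-(3-phenylpropanoyl)-1,3-benzodioxol-5-yl]-3-phenylprop-2-enoate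
Product: 11 (Z)-2-[6-methoxy-7-(3-phenylpropanoyl)-1,3-benzodioxol-5-yl]-3-phenylprop-2-enoic acid
Conditions: LiOH, THF/MeOH/H2O, 40 °C; then 1 M HCl
Reagents that add atoms: lithium hydroxide, [Li+].[OH-]
Why: Saponification (acyl–oxygen ester hydrolysis) of the methyl ester by hydroxide, under which the ketone, the acetal and the alkene geometry should be stable, followed by acidification to the free acid.

Step 8
Reactants: 11 (Z)-2-[6-methoxy-7-(3-phenylpropanoyl)-1,3-benzodioxol-5-yl]-3-phenylprop-2-enoic acid
Product: 12 (Z)-3-benzylidene-4-methoxy-6,7-methylenedioxy-5-(3-phenylpropanoyl)-1-benzofuran-2(3H)-one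
Conditions: Pd(OAc)2 (10 mol %), Ac-Gly-OH (20 mol %), PhI(OAc)2 (1.5 equiv), KOAc (2 equiv), t-BuOH, 80 °C
Reagents that add atoms: none
Why: Proposed new method: the potassium carboxylate of 11 binds divalent palladium, the N-acetylglycine ligand serves as internal base in a concerted metalation–deprotonation of the single C–H of the benzodioxole ring (C7a of the benzofuranone), and PhI(OAc)2 oxidises the six-membered palladacycle to tetravalent palladium, from which C–O reductive elimination forms the C7a–O1 bond; the closest known reaction is the Pd(OAc)2/PhI(OAc)2 lactonisation of arylacetic acids to benzofuran-2(3H)-ones, extended here to an acid whose alpha carbon is sp2 and so carries no oxidisable alpha hydrogen. The five-membered lactone ring closes by this reductive elimination, a ring contraction of the six-membered palladacycle in which the carboxylate oxygen bonds to the palladated carbon. No stereocentre is formed, and the Z alkene set in steps 5 and 6 should survive because neither alkene carbon bonds to palladium. The selectivity required is palladation at C7a and not at an ortho C–H of the benzylidene phenyl that sits cis to the carboxyl; C7a–H is the only C–H on the central ring, is acidified by the adjacent tied-back dioxole oxygen and is reached through a six-membered palladacycle, whereas the phenyl C–H would need a seven-membered one. The conformer with the carboxyl turned to the C7a side puts only the small vinyl hydrogen next to the C4 methoxy group, and the masked catechol, the ketone and the electron-poor trisubstituted alkene are not expected to react with PhI(OAc)2 at this temperature.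

Step 9
Reactants: 12 (Z)-3-benzylidene-4-methoxy-6,7-methylenedioxy-5-(3-phenylpropanoyl)-1-benzofuran-2(3H)-one
Product: 14 (Z)-3-benzylidene-6,7-dihydroxy-4-methoxy-5-(3-phenylpropanoyl)-1-benzofuran-2(3H)-one, via O-dichloroboryl chloromethyl ether 13 (not isolated)
Conditions: BCl3 (2.5 equiv), CH2Cl2, –78 → –20 °C; then H2O
Reagents that add atoms: none
Why: Lewis acid cleavage of a methylenedioxy acetal, in which BCl3 bound to the C5 ketone carbonyl chelates the coplanar C6 acetal oxygen, the activated O–CH2 bond should break to a chloromethyl ether faster than chloride can demethylate the C4 ether by SN2 at this temperature, the ketone is then held in the boron chelate, and water hydrolyses the borate and the chloromethyl ether to the catechol with loss of formaldehyde.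

**Compound list**

1 | sesamol (1,3-benzodioxol-5-ol) | Oc1ccc2OCOc2c1 | starting material
2 | 5-methoxy-1,3-benzodioxole | COc1ccc2OCOc2c1 | intermediate
3 | 3-phenylpropanal | O=CCCc1ccccc1 | starting material
4 | 4-lithio-5-methoxy-1,3-benzodioxole (aryllithium, not isolated) | COc1ccc2OCOc2c1[Li] | intermediate
5 | rac-1-(5-methoxy-1,3-benzodioxol-4-yl)-3-phenylpropan-1-ol | COc1ccc2OCOc2c1C(O)CCc1ccccc1 | intermediate
6 | 1-(5-methoxy-1,3-benzodioxol-4-yl)-3-phenylpropan-1-one | COc1ccc2OCOc2c1C(=O)CCc1ccccc1 | intermediate
7 | 1-(6-iodo-5-methoxy-1,3-benzodioxol-4-yl)-3-phenylpropan-1-one | COc1c(I)cc2OCOc2c1C(=O)CCc1ccccc1 | intermediate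
8 | methyl 3-phenylpropiolate | COC(=O)C#Cc1ccccc1 | starting material
9 | methyl (E)-3-phenyl-2-(tributylstannyl)prop-2-enoate | CCCC[Sn](CCCC)(CCCC)/C(=C/c1ccccc1)C(=O)OC | intermediate
10 | methyl (Z)-2-[6-methoxy-7-(3-phenylpropanoyl)-1,3-benzodioxol-5-yl]-3-phenylprop-2-enoate | COc1c(C(=O)CCc2ccccc2)c2OCOc2cc1/C(=C/c1ccccc1)C(=O)OC | intermediate
11 | (Z)-2-[6-methoxy-7-(3-phenylpropanoyl)-1,3-benzodioxol-5-yl]-3-phenylprop-2-enoic acid | COc1c(C(=O)CCc2ccccc2)c2OCOc2cc1/C(=C/c1ccccc1)C(=O)O | intermediate
12 | (Z)-3-benzylidene-4-methoxy-6,7-methylenedioxy-5-(3-phenylpropanoyl)-1-benzofuran-2(3H)-one | COc1c(C(=O)CCc2ccccc2)c2OCOc2c2c1/C(=C/c1ccccc1)C(=O)O2 | intermediate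
13 | (Z)-3-benzylidene-7-(chloromethoxy)-6-(dichloroboryloxy)-4-methoxy-5-(3-phenylpropanoyl)-1-benzofuran-2(3H)-one (not isolated) | COc1c(C(=O)CCc2ccccc2)c(OB(Cl)Cl)c(OCCl)c2c1/C(=C/c1ccccc1)C(=O)O2 | intermediate
14 | (Z)-3-benzylidene-6,7-dihydroxy-4-methoxy-5-(3-phenylpropanoyl)-1-benzofuran-2(3H)-one | COc1c(C(=O)CCc2ccccc2)c(O)c(O)c2c1/C(=C/c1ccccc1)C(=O)O2 | target

**Summary**

Total step count: 9. Longest linear sequence: 8 steps (steps 1, 2, 3, 4, 6, 7, 8, 9); step 5 is a one-step side branch.

Steps most likely to fail:

1. Step 8 (proposed new method). Palladation may not take place at C7a with an sp2 alpha carbon, it may divert to the benzylidene phenyl ring through the larger palladacycle and end in a coumarin, or the oxidant may degrade the substrate before C–O reductive elimination. The fallback brings in the C7a oxygen by sterically controlled C–H borylation and closes the lactone by acyl transfer; it sets out from 2 (and uses 9) and comes back at 12.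
   - Aryllithium 4, made from 2 as in step 2, would be quenched with N-methoxy-N-methylcarbamoyl chloride to give the Weinreb amide N,5-dimethoxy-N-methyl-1,3-benzodioxole-4-carboxamide F1. This compound is used instead of 6 because the side-chain phenyl ring of 6 would also be borylated.
   - Borylation with [Ir(OMe)(cod)]2, 4,4'-di-tert-butyl-2,2'-bipyridine and B2pin2 should go at C7, the only ring C–H not ortho to the methoxy group and the one next to a dioxole oxygen, to give N,5-dimethoxy-N-methyl-7-(4,4,5,5-tetramethyl-1,3,2-dioxaborolan-2-yl)-1,3-benzodioxole-4-carboxamide F2.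
   - H2O2/NaOH would oxidise the boronate to the phenol 7-hydroxy-N,5-dimethoxy-N-methyl-1,3-benzodioxole-4-carboxamide F3.
   - Excess 2-phenylethylmagnesium bromide would convert the amide into 1-(7-hydroxy-5-methoxy-1,3-benzodioxol-4-yl)-3-phenylpropan-1-one F4.
   - NIS would iodinate the single free position of the central ring to give 1-(7-hydroxy-6-iodo-5-methoxy-1,3-benzodioxol-4-yl)-3-phenylpropan-1-one F5.
   - Stille coupling with 9 under the conditions of step 6 would give methyl (Z)-2-[4-hydroxy-6-methoxy-7-(3-phenylpropanoyl)-1,3-benzodioxol-5-yl]-3-phenylprop-2-enoate F6, whose phenol should close onto the ester (cat. TsOH, toluene, if not spontaneous) to give 12.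

2. Step 9. Boron-assisted demethylation of the C4 methyl ether ortho to the ketone may compete with acetal opening, or the lactone may open during work-up. The fallback removes the acetal oxidatively, with no Lewis acid; it sets out from 12 and comes back at 14.
   - Pb(OAc)4 in benzene at 50 °C would acetoxylate the acetal CH2 to give (Z)-6,7-(acetoxymethylenedioxy)-3-benzylidene-4-methoxy-5-(3-phenylpropanoyl)-1-benzofuran-2(3H)-one F7, racemic at the acetal carbon.
   - Aqueous acetic acid in THF would hydrolyse F7 through the catechol monoformate to 14.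

3. Step 6. Transmetalation of the hindered alpha-stannyl acrylate to the ortho-substituted, electron-rich arylpalladium species may be slow, so that protodestannylation, homocoupling or cine substitution take over. The fallback reverses the polarity of the coupling; it sets out from 7 and 9 and comes back at 10.
   - Miyaura borylation of 7 (B2pin2, PdCl2(dppf), KOAc, dioxane, 80 °C) would give 1-[5-methoxy-6-(4,4,5,5-tetramethyl-1,3,2-dioxaborolan-2-yl)-1,3-benzodioxol-4-yl]-3-phenylpropan-1-one F8.
   - Iododestannylation of 9 with I2 in CH2Cl2, which goes with retention, would give methyl (E)-2-iodo-3-phenylprop-2-enoate F9.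
   - Suzuki–Miyaura coupling of F8 with F9 (Pd(PPh3)4, K3PO4, dioxane/H2O, 60 °C) would give 10 with retention of the alkene geometry.

**Further compounds**

F1 | step 8 | N,5-dimethoxy-N-methyl-1,3-benzodioxole-4-carboxamide | COc1ccc2OCOc2c1C(=O)N(C)OC
F2 | step 8 | N,5-dimethoxy-N-methyl-7-(4,4,5,5-tetramethyl-1,3,2-dioxaborolan-2-yl)-1,3-benzodioxole-4-carboxamide | COc1cc(B3OC(C)(C)C(C)(C)O3)c2OCOc2c1C(=O)N(C)OC
F3 | step 8 | 7-hydroxy-N,5-dimethoxy-N-methyl-1,3-benzodioxole-4-carboxamide | COc1cc(O)c2OCOc2c1C(=O)N(C)OC
F4 | step 8 | 1-(7-hydroxy-5-methoxy-1,3-benzodioxol-4-yl)-3-phenylpropan-1-one | COc1cc(O)c2OCOc2c1C(=O)CCc1ccccc1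
F5 | step 8 | 1-(7-hydroxy-6-iodo-5-methoxy-1,3-benzodioxol-4-yl)-3-phenylpropan-1-one | COc1c(I)c(O)c2OCOc2c1C(=O)CCc1ccccc1
F6 | step 8 | methyl (Z)-2-[4-hydroxy-6-methoxy-7-(3-phenylpropanoyl)-1,3-benzodioxol-5-yl]-3-phenylprop-2-enoate | COc1c(C(=O)CCc2ccccc2)c2OCOc2c(O)c1/C(=C/c1ccccc1)C(=O)OC
F7 | step 9 | (Z)-6,7-(acetoxymethylenedioxy)-3-benzylidene-4-methoxy-5-(3-phenylpropanoyl)-1-benzofuran-2(3H)-one (racemic at the acetal carbon) | COc1c(C(=O)CCc2ccccc2)c2OC(OC(C)=O)Oc2c2c1/C(=C/c1ccccc1)C(=O)O2
F8 | step 6 | 1-[5-methoxy-6-(4,4,5,5-tetramethyl-1,3,2-dioxaborolan-2-yl)-1,3-benzodioxol-4-yl]-3-phenylpropan-1-one | COc1c(B3OC(C)(C)C(C)(C)O3)cc2OCOc2c1C(=O)CCc1ccccc1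
F9 | step 6 | methyl (E)-2-iodo-3-phenylprop-2-enoate | COC(=O)/C(I)=C\c1ccccc1
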